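**Remark on the chemistry.** The target has no stereocentre, no stereogenic axis and no configurable double bond, so only one stereoisomer exists. The SMILES is taken as that single achiral compound and no stereocontrol is planned. Orsellinic acid (2,4-dihydroxy-6-methylbenzoic acid) is assumed to be a purchasable building block.

Locants used below: rings A (trimethoxytoluoyl), B (central orsellinoyl) and C (terminal orsellinic acid). Within each ring C1 carries the carboxyl carbon C7, and O2 and O4 are the ortho and para oxygens (for example C7B, O4C).

## The problem

Target 16 is a tridepside in which ring A (2,3,4-trimethoxy-6-methylbenzoyl), ring B (2-hydroxy-6-methylbenzoyl, acylated on O4) and ring C (2-hydroxy-6-methylbenzoic acid, acylated on O4) are joined by two aryl ester bonds, C7A(=O)–O4B and C7B(=O)–O4C. With no stereocentre, the difficulty lies entirely in connectivity and chemoselection. Each ester carbonyl sits on a ring carbon flanked by two ortho substituents (OCH3/CH3 on A, OH/CH3 on B), so acyl transfer from a preformed benzoic acid to an ester-deactivated phenol is slow and is usually paid for with protecting groups and forcing activation. The oxygens of rings B and C must end up differentiated: two acylated para oxygens, two free chelated ortho phenols and one free acid. The aryl esters are cleaved or scrambled by alkoxide, hydroxide and free phenoxide, the salicylic acid terminus loses CO2 when heated with acid or base, and ring A is electron-rich enough to be halogenated. The enabling feature is ring B itself: C7B, C2B and C4B carry oxygen on alternate carbons and C6B carries a methyl group, which is the pattern of a head-to-tail tetraketide (a 3,5,7-trioxooctanoyl chain) closed by an aldol bond C1B–C6B, with the chain's carboxyl terminus C7B being the carbon bonded to O4C. The B–C ester can therefore be made while C7B is still an unhindered ketene carbon, and the hindered arene grown around it afterwards.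

## Retrosynthesis

**16 ⇒ 15.** The O–CH2Ph bond of the ring C carboxylate is cut last. A benzyl ester is the only protecting group in the plan and is removed by neutral hydrogenolysis, the one deprotection that leaves aryl esters and a decarboxylation-prone salicylic acid untouched. Hydrolytic ester cleavage would attack both depside bonds first.

**15 ⇒ 9 + 14 (from 13).** The C7A(=O)–O4B bond is cut. Ring A is the only unit that is an acid without a phenol, so it can be fully activated as chloride 14 without self-condensation. Benzyl lecanorate 9 offers one non-chelated phenol (O4B) beside two chelated ones (O2B, O2C). Cutting the B–C bond at this stage instead would demand activation of a di-ortho-substituted salicylic acid. The forward reaction must mono-acylate O4B and must not let phenoxide attack the B–C ester.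

**9 ⇒ 5 + 3 (through 6, 7 and 8).** This is the key disconnection. Two bonds are cut together: the depside bond C7B(=O)–O4C and the ring bond C1B–C6B. Ring B unravels to the acyclic aryl triketo ester 7, which is the adduct of phenol 5 with acylketene 6, and 6 is stored as dioxinone 3. Cutting the ester alone would require a 4-O-protected orsellinic acid and a coupling at a hindered carbonyl (Alternative 1). Here the ester forms at an sp carbon with no ortho neighbours, ring B needs no protecting group, and it is born with O4B free and O2B chelated, exactly as the next step requires. The precursor side is one arene and a C8 chain, against two differentiated arenes in 9. The forward reaction must capture 6 intermolecularly at O4 of 5 and must close the chain by aldol and not by acyl transfer.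

**5 ⇒ 4.** Only the O–CH2Ph bond of the ester is cut, and ring C is bought intact as orsellinic acid 4. The carboxyl of ring C never has to act as an acyl donor, so its two ortho substituents do not matter: the ester is made by alkylation of the carboxylate at the benzylic carbon of benzyl bromide. Growing ring C from 3 as well would spend a second portion of the two-step dioxinone on a ring that offers no connectivity problem. The forward reaction must alkylate the carboxylate and leave both phenols free.

**3 ⇒ 2 ⇒ 1.** The two C–C bonds between acetyl units are cut. Dioxinone 2 is acetylated at its terminal methyl through the dianion, and 2 itself comes from γ-acetylation of the commercial diketene–acetone adduct 1. Both are short, precedented operations on commodity reagents.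

**13 ⇒ 12 ⇒ 10.** The C1A–C7A bond is cut. Commercial 3,4,5-trimethoxytoluene 10 has two equivalent free positions, so formylation can give only aldehyde 12 (via iminium salt 11), and oxidation gives acid 13.

## Roads not taken

Alternative 1: the classical depside synthesis, which is the most obvious route. Only the two ester C(=O)–O bonds are cut, and each is formed from a preformed benzoic acid with a dehydrating agent, the phenols being protected as benzyl ethers. The forward key step would be condensation of 2,4-bis(benzyloxy)-6-methylbenzoic acid A1 with 5 to give the protected didepside A2.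
- The acyl carbon of A1 lies between an ortho benzyloxy and an ortho methyl group, so attack by the deactivated phenol is slow and needs strong activation.
- A1 itself costs two operations from 4 (per-benzylation, then hydrolysis of a hindered benzyl ester).
- Hydrogenolysis of A2 removes every benzyl group at once and gives lecanoric acid A3, in which the acylation site O4B is no longer distinguished from the free carboxyl.
- Repairing this with an orthogonal silyl ether, or reversing the order of the two couplings, turns the approach into the fallbacks given below for steps 4 and 7. Even those need three or four operations for the B–C bond, against one in step 4, and still activate a di-ortho-substituted carboxyl.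

Alternative 2: a benzodioxinone as latent acyl donor. The B–C ester is cut, but ring B is kept as its acetonide A4 (7-hydroxy-2,2,5-trimethyl-4H-1,3-benzodioxin-4-one), which has a single free phenol. Acylation with 14 would give A5, and the forward key step would be opening of the dioxinone ring of A5 by phenol 5 (photochemically or as its phenoxide) to give 15.
- Irradiation near 300 nm falls where the aryl ester of A5 can undergo photo-Fries rearrangement and where 5 absorbs competitively.
- Phenoxide opening asks a poor nucleophile to attack a di-ortho-substituted carbonyl while the same phenoxide can cleave the A–B ester of A5.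
- The acyl transfer still occurs at a hindered aromatic carbonyl, which the chosen plan avoids, and no step is saved.

Alternative 3: cutting the aryl–carbonyl bond C1B–C7B. The forward key step would be a palladium-catalysed aryloxycarbonylation of aryl iodide A7 with carbon monoxide and phenol 5 to give 15.
- A7 would come from iodination of the orcinol monoester A6 at the carbon between OH and CH3. The positions para to the free OH and between the two oxygens are at least as reactive, so the regiochemical problem is moved, not solved.
- CO insertion at a di-ortho-substituted, ortho-hydroxy aryl iodide and C–O bond formation with a weakly nucleophilic phenoxide are the slow cases of carbonylation.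
- The base and temperature needed put the A–B ester at risk, and the route is no shorter.

Key step: step 4

## Route

Step 1
Reactants: 1 2,2,6-trimethyl-4H-1,3-dioxin-4-one
Product: 2 2,2-dimethyl-6-(2-oxopropyl)-4H-1,3-dioxin-4-one
Conditions: LiHMDS (1.0 equiv), THF, −78 °C; AcCl (0.5 equiv), −78 °C; aq. HCl
Reagents that add atoms: acetyl chloride CC(=O)Cl
Why: γ-Deprotonation of the 6-methyl group of the vinylogous ester and C-acylation at that carbon (crossed vinylogous Claisen condensation); half of the anion serves as base because 2 is more acidic than 1, and unchanged 1 can be recovered.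

Step 2
Reactants: 2 2,2-dimethyl-6-(2-oxopropyl)-4H-1,3-dioxin-4-one
Product: 3 6-(2,4-dioxopentyl)-2,2-dimethyl-4H-1,3-dioxin-4-one
Conditions: LDA (commercial solution, 2.2 equiv), THF, −78 °C; MeC(O)N(OMe)Me, −78 → −20 °C; aq. HCl to pH 2–3
Reagents that add atoms: N-methoxy-N-methylacetamide CC(=O)N(C)OC
Why: Double deprotonation (activated methylene, then terminal methyl) and acylation at the last-formed, more basic terminal carbanion (β-dicarbonyl dianion acylation); the chelated tetrahedral adduct persists until the acidic quench, which prevents a second addition and base-induced cyclisation of 3.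

Step 3
Reactants: 4 2,4-dihydroxy-6-methylbenzoic acid (orsellinic acid)
Product: 5 benzyl 2,4-dihydroxy-6-methylbenzoate (benzyl orsellinate)
Conditions: BnBr (1.05 equiv), KHCO3 (1.1 equiv), DMF, rt
Reagents that add atoms: benzyl bromide BrCc1ccccc1
Why: Carboxylate O-alkylation (SN2 at the benzylic carbon); bicarbonate deprotonates only the carboxylic acid and not the phenols, so the ester forms without phenol benzylation and without acyl transfer at the hindered carboxyl carbon. Room temperature avoids decarboxylation of the salicylic acid.

Step 4
Reactants: 3 6-(2,4-dioxopentyl)-2,2-dimethyl-4H-1,3-dioxin-4-one; 5 benzyl 2,4-dihydroxy-6-methylbenzoate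
Product: 9 benzyl 4-[(2,4-dihydroxy-6-methylbenzoyl)oxy]-2-hydroxy-6-methylbenzoate (benzyl lecanorate), via acylketene 6 (not isolated), via aryl triketo ester 7 (not isolated), via aryl cyclic aldol 8 (not isolated)
Conditions: 5 (2 equiv, 0.5 M), PhMe, 105 °C, slow addition of 3 (1 equiv); then Et3N (1 equiv), CH2Cl2, 0 °C → rt; then TFA, 0 °C → rt
Reagents that add atoms: none
Why: Proposed new method: the closest known reaction type is the thermolysis of diketo-dioxinones in the presence of aliphatic alcohols followed by base/acid aromatisation to alkyl resorcylates, together with the known capture of simple acylketenes by phenols; new here is a phenol as the trap for the triketide ketene and survival of the resulting aryl ester through the aromatisation. Retro-[4+2] cycloreversion of 3 expels acetone and unmasks acylketene 6, whose sp carbon has no ortho neighbours and should add the non-chelated 4-OH of 5 to give aryl triketo ester 7. Triethylamine then enolises chain carbon C2 (more acidic next to an aryl ester), which adds to the C7 methyl ketone and closes ring B by a 6-(enolendo)-exo-trig aldol to 8; E1cB loss of water across C6–C7 and enolisation of the C3 and C5 carbonyls, completed by acid, give the arene. No stereocentre is created: the carbinol carbon of 8 forms as a racemate and becomes sp2 on dehydration. Three selectivities are needed: (i) O4 over O2 of 5, secured by the hydrogen bond that ties O2–H to the ester carbonyl; (ii) intermolecular capture of 6 over its own cyclisation onto an enol oxygen to a 4-hydroxy-2-pyranone, favoured by a high concentration and excess of 5 with slow addition of 3; (iii) the aldol mode over the two acyl-transfer modes that would expel 5 (C6→C1 Claisen closure to an acylphloroglucinol and O5→C1 lactonisation). For (iii), the C7 ketone is the more electrophilic carbonyl, the ester carbonyl is deactivated by conjugation with the C2=C3 enol, and a weak amine base at low temperature in a non-nucleophilic solvent keeps alkoxide and hydroxide out. Once ring B is aromatic, its ester carbonyl lies between the chelating C2–OH and the C6–CH3 and should be inert; excess 5 is recoverable, and phenoxide exchange at the ester of 7 by 5 is degenerate.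

Step 5
Reactants: 10 1,2,3-trimethoxy-5-methylbenzene (3,4,5-trimethoxytoluene)
Product: 12 2,3,4-trimethoxy-6-methylbenzaldehyde, via aryl iminium salt 11 (not isolated)
Conditions: POCl3, DMF, 0 → 80 °C; then H2O, 60 °C
Reagents that add atoms: N,N-dimethylformamide CN(C)C=O; water O
Why: Vilsmeier–Haack formylation; the two free ring positions of 10 are equivalent by symmetry and are activated ortho and para by methoxy groups, so hydrolysis of iminium salt 11 can give only one aldehyde.

Step 6
Reactants: 12 2,3,4-trimethoxy-6-methylbenzaldehyde
Product: 13 2,3,4-trimethoxy-6-methylbenzoic acid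
Conditions: NaClO2, NaH2PO4, 2-methyl-2-butene, t-BuOH/H2O, 0 °C → rt
Reagents that add atoms: sodium chlorite [Na+].[O-]Cl=O
Why: Pinnick oxidation of the aldehyde under buffered conditions that leave aryl methyl ethers untouched; 2-methyl-2-butene scavenges the hypochlorous acid that could otherwise chlorinate C5 of the electron-rich ring.

Step 7
Reactants: 13 2,3,4-trimethoxy-6-methylbenzoic acid; 9 benzyl 4-[(2,4-dihydroxy-6-methylbenzoyl)oxy]-2-hydroxy-6-methylbenzoate
Product: 15 benzyl 2-hydroxy-4-({2-hydroxy-6-methyl-4-[(2,3,4-trimethoxy-6-methylbenzoyl)oxy]benzoyl}oxy)-6-methylbenzoate, via acid chloride 14 (not isolated)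
Conditions: (COCl)2, DMF (cat.), CH2Cl2, 0 °C → rt, evaporate; then 9, Et3N (1.1 equiv), DMAP (5 mol %), CH2Cl2, −20 → 0 °C
Reagents that add atoms: none
Why: Acid chloride formation followed by nucleophile-catalysed acylation of a phenol; of the three OH groups of 9 only O4B is not hydrogen-bonded to an ortho ester carbonyl and it is the most acidic, so one equivalent of base and of hindered chloride 14 should acylate it selectively, as in the standard 4-O-selective acylation of 2,4-dihydroxybenzoates. Low temperature and catalytic DMAP spare the hindered B–C ester.

Step 8
Reactants: 15 benzyl 2-hydroxy-4-({2-hydroxy-6-methyl-4-[(2,3,4-trimethoxy-6-methylbenzoyl)oxy]benzoyl}oxy)-6-methylbenzoate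
Product: 16 2-hydroxy-4-({2-hydroxy-6-methyl-4-[(2,3,4-trimethoxy-6-methylbenzoyl)oxy]benzoyl}oxy)-6-methylbenzoic acid (CNP0332884.0)
Conditions: H2 (1 atm), 10% Pd/C, EtOAc, rt
Reagents that add atoms: none
Why: Hydrogenolysis of a benzyl ester under neutral conditions; aryl esters, aryl methyl ethers and phenols are inert to H2/Pd–C at room temperature, and the acid is freed without the heat, acid or base that would promote decarboxylation or depside cleavage.

## Compound list

1 | 2,2,6-trimethyl-4H-1,3-dioxin-4-one | CC1=CC(=O)OC(C)(C)O1 | starting material
2 | 2,2-dimethyl-6-(2-oxopropyl)-4H-1,3-dioxin-4-one | CC(=O)CC1=CC(=O)OC(C)(C)O1 | intermediate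
3 | 6-(2,4-dioxopentyl)-2,2-dimethyl-4H-1,3-dioxin-4-one | CC(=O)CC(=O)CC1=CC(=O)OC(C)(C)O1 | intermediate
4 | 2,4-dihydroxy-6-methylbenzoic acid (orsellinic acid) | Cc1cc(O)cc(O)c1C(=O)O | starting material
5 | benzyl 2,4-dihydroxy-6-methylbenzoate (benzyl orsellinate) | Cc1cc(O)cc(O)c1C(=O)OCc1ccccc1 | intermediate
6 | 3,5,7-trioxooct-1-en-1-one (acylketene) | CC(=O)CC(=O)CC(=O)C=C=O | intermediate (not isolated)
7 | benzyl 2-hydroxy-6-methyl-4-[(3,5,7-trioxooctanoyl)oxy]benzoate | CC(=O)CC(=O)CC(=O)CC(=O)Oc1cc(C)c(C(=O)OCc2ccccc2)c(O)c1 | intermediate (not isolated)
8 | benzyl 4-[(2,6-dihydroxy-6-methyl-4-oxocyclohex-1-ene-1-carbonyl)oxy]-2-hydroxy-6-methylbenzoate (racemic) | CC1(O)CC(=O)CC(O)=C1C(=O)Oc1cc(C)c(C(=O)OCc2ccccc2)c(O)c1 | intermediate (not isolated)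
9 | benzyl 4-[(2,4-dihydroxy-6-methylbenzoyl)oxy]-2-hydroxy-6-methylbenzoate (benzyl lecanorate) | Cc1cc(O)cc(O)c1C(=O)Oc1cc(C)c(C(=O)OCc2ccccc2)c(O)c1 | intermediate
10 | 1,2,3-trimethoxy-5-methylbenzene (3,4,5-trimethoxytoluene) | COc1cc(C)cc(OC)c1OC | starting material
11 | N-methyl-N-[(2,3,4-trimethoxy-6-methylphenyl)methylidene]methanaminium chloride | COc1cc(C)c(C=[N+](C)C)c(OC)c1OC.[Cl-] | intermediate (not isolated)
12 | 2,3,4-trimethoxy-6-methylbenzaldehyde | COc1cc(C)c(C=O)c(OC)c1OC | intermediate
13 | 2,3,4-trimethoxy-6-methylbenzoic acid | COc1cc(C)c(C(=O)O)c(OC)c1OC | intermediate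
14 | 2,3,4-trimethoxy-6-methylbenzoyl chloride | COc1cc(C)c(C(=O)Cl)c(OC)c1OC | intermediate (not isolated)
15 | benzyl 2-hydroxy-4-({2-hydroxy-6-methyl-4-[(2,3,4-trimethoxy-6-methylbenzoyl)oxy]benzoyl}oxy)-6-methylbenzoate | COc1cc(C)c(C(=O)Oc2cc(C)c(C(=O)Oc3cc(C)c(C(=O)OCc4ccccc4)c(O)c3)c(O)c2)c(OC)c1OC | intermediate
16 | 2-hydroxy-4-({2-hydroxy-6-methyl-4-[(2,3,4-trimethoxy-6-methylbenzoyl)oxy]benzoyl}oxy)-6-methylbenzoic acid | COc1cc(C)c(C(=O)Oc2cc(C)c(C(=O)Oc3cc(C)c(C(=O)O)c(O)c3)c(O)c2)c(OC)c1OC | target

## Step count and risk

Total step count: 8. Longest linear sequence: 5 (steps 1, 2, 4, 7, 8); the ring C branch (step 3) joins at step 4 and the ring A branch (steps 5, 6) joins at step 7.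

**Step 4 (key step, Proposed new method).** Two processes are most likely to fail. During thermolysis, the ketene may cyclise onto its own enol oxygen, or oligomerise, faster than the ester-deactivated phenol captures it. During base treatment, acyl transfer may compete with the aldol: Claisen closure onto the ester carbon, lactonisation by the C5 enol oxygen, or exchange with the phenoxide of the product. Each of these expels the phenol, because an aryloxide is a far better leaving group than the alkoxides for which the sequence is established.

Fallback (known chemistry, same bond order): it sets out from 5 and returns at 9. Compound 5 is silylated selectively at its non-chelated 4-OH (TIPSCl, imidazole) to give benzyl 2-hydroxy-6-methyl-4-[(triisopropylsilyl)oxy]benzoate F1. Hydrogenolysis frees 2-hydroxy-6-methyl-4-[(triisopropylsilyl)oxy]benzoic acid F2. F2 is condensed with a second portion of 5 by DCC in toluene, the classical depside coupling of a chelated o-hydroxy acid, to give benzyl 2-hydroxy-4-({2-hydroxy-6-methyl-4-[(triisopropylsilyl)oxy]benzoyl}oxy)-6-methylbenzoate F3. Buffered fluoride (TBAF/AcOH) then removes the silyl group to give 9, and steps 7 and 8 follow unchanged.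

**Step 7.** The di-ortho-substituted chloride may react sluggishly, so that forcing leads to acylation at a chelated phenol as well. Alternatively the phenoxide of 9 formed under basic conditions may attack a depside carbonyl and scramble the esters.

Fallback (the order of the two esterifications is reversed): it sets out from 5 and 13 (activated as chloride 14) and returns at 15. Compound 5, which has only one free and one chelated phenol, is acylated with 14 to give benzyl 2-hydroxy-6-methyl-4-[(2,3,4-trimethoxy-6-methylbenzoyl)oxy]benzoate F4. Hydrogenolysis gives 2-hydroxy-6-methyl-4-[(2,3,4-trimethoxy-6-methylbenzoyl)oxy]benzoic acid F5. F5 is condensed with a second portion of 5 by DCC in toluene to give 15, which goes on to step 8.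

**Step 2.** The dianion may be acylated on oxygen, or the second deprotonation may be incomplete. Product 3 may also cyclise under base to a benzodioxinone if the mixture warms before the acidic quench.

Fallback (a malonate route that avoids the dianion): it sets out from 1 and returns at 3, replacing steps 1 and 2. The γ-anion of 1 is acylated with allyl malonyl chloride to give allyl 4-(2,2-dimethyl-4-oxo-4H-1,3-dioxin-6-yl)-3-oxobutanoate F6. Soft enolisation with MgCl2 and pyridine and C-acetylation with acetyl chloride give allyl 2-acetyl-4-(2,2-dimethyl-4-oxo-4H-1,3-dioxin-6-yl)-3-oxobutanoate F7. Pd(PPh3)4 and morpholine then effect deallylation and decarboxylation to give 3.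

**Step 6.** Electrophilic chlorination of the electron-rich ring at C5 may occur if hypochlorous acid escapes the scavenger, and oxidation of the di-ortho-substituted aldehyde may be slow.

Fallback (the carboxyl carbon is introduced as CO2, with no aldehyde): it sets out from 10 and returns at 13, replacing steps 5 and 6. Compound 10 is brominated with NBS in acetonitrile to give 1-bromo-2,3,4-trimethoxy-6-methylbenzene F8. Bromine–lithium exchange with n-BuLi at −78 °C gives (2,3,4-trimethoxy-6-methylphenyl)lithium F9, which is carboxylated with CO2 and acidified to give 13.

## Further compounds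

F1 | step 4 | benzyl 2-hydroxy-6-methyl-4-[(triisopropylsilyl)oxy]benzoate | Cc1cc(O[Si](C(C)C)(C(C)C)C(C)C)cc(O)c1C(=O)OCc1ccccc1
F2 | step 4 | 2-hydroxy-6-methyl-4-[(triisopropylsilyl)oxy]benzoic acid | Cc1cc(O[Si](C(C)C)(C(C)C)C(C)C)cc(O)c1C(=O)O
F3 | step 4 | benzyl 2-hydroxy-4-({2-hydroxy-6-methyl-4-[(triisopropylsilyl)oxy]benzoyl}oxy)-6-methylbenzoate | Cc1cc(O[Si](C(C)C)(C(C)C)C(C)C)cc(O)c1C(=O)Oc1cc(C)c(C(=O)OCc2ccccc2)c(O)c1
F4 | step 7 | benzyl 2-hydroxy-6-methyl-4-[(2,3,4-trimethoxy-6-methylbenzoyl)oxy]benzoate | COc1cc(C)c(C(=O)Oc2cc(C)c(C(=O)OCc3ccccc3)c(O)c2)c(OC)c1OC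
F5 | step 7 | 2-hydroxy-6-methyl-4-[(2,3,4-trimethoxy-6-methylbenzoyl)oxy]benzoic acid | COc1cc(C)c(C(=O)Oc2cc(C)c(C(=O)O)c(O)c2)c(OC)c1OC
F6 | step 2 | allyl 4-(2,2-dimethyl-4-oxo-4H-1,3-dioxin-6-yl)-3-oxobutanoate | C=CCOC(=O)CC(=O)CC1=CC(=O)OC(C)(C)O1
F7 | step 2 | allyl 2-acetyl-4-(2,2-dimethyl-4-oxo-4H-1,3-dioxin-6-yl)-3-oxobutanoate | C=CCOC(=O)C(C(C)=O)C(=O)CC1=CC(=O)OC(C)(C)O1
F8 | step 6 | 1-bromo-2,3,4-trimethoxy-6-methylbenzene | COc1cc(C)c(Br)c(OC)c1OC
F9 | step 6 | (2,3,4-trimethoxy-6-methylphenyl)lithium | COc1cc(C)c([Li])c(OC)c1OC
A1 | alternative 1 | 2,4-bis(benzyloxy)-6-methylbenzoic acid | Cc1cc(OCc2ccccc2)cc(OCc2ccccc2)c1C(=O)O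
A2 | alternative 1 | benzyl 4-{[2,4-bis(benzyloxy)-6-methylbenzoyl]oxy}-2-hydroxy-6-methylbenzoate | Cc1cc(OCc2ccccc2)cc(OCc2ccccc2)c1C(=O)Oc1cc(C)c(C(=O)OCc2ccccc2)c(O)c1
A3 | alternative 1 | 4-[(2,4-dihydroxy-6-methylbenzoyl)oxy]-2-hydroxy-6-methylbenzoic acid (lecanoric acid) | Cc1cc(O)cc(O)c1C(=O)Oc1cc(C)c(C(=O)O)c(O)c1
A4 | alternative 2 | 7-hydroxy-2,2,5-trimethyl-4H-1,3-benzodioxin-4-one | Cc1cc(O)cc2c1C(=O)OC(C)(C)O2
A5 | alternative 2 | 2,2,5-trimethyl-4-oxo-4H-1,3-benzodioxin-7-yl 2,3,4-trimethoxy-6-methylbenzoate | COc1cc(C)c(C(=O)Oc2cc(C)c3c(c2)OC(C)(C)OC3=O)c(OC)c1OC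
A6 | alternative 3 | 3-hydroxy-5-methylphenyl 2,3,4-trimethoxy-6-methylbenzoate | COc1cc(C)c(C(=O)Oc2cc(C)cc(O)c2)c(OC)c1OC
A7 | alternative 3 | 3-hydroxy-4-iodo-5-methylphenyl 2,3,4-trimethoxy-6-methylbenzoate | COc1cc(C)c(C(=O)Oc2cc(C)c(I)c(O)c2)c(OC)c1OC
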